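(The data stem from a simulated flask on assumed constants; the scatter is artificial.)

The closed flask zeta and the stirred tank eta take the same E, for 25 min in the flask and for that mean residence time in the tank, and you want to know which gives more G, zeta at its end or eta at its outlet.

| flask | E | remark | time |
|---|---|---|---|
| cedar | 1.5 M | run made earlier |  |
| larch | 2.1 M | run made earlier |  |
| zeta | 1.5 M | a closed flask charged with all of it at once and left for 25 min | 25 min |
| eta | 1.5 M | one stirred flow tank at steady state, fed with the mixture as stated, mean residence time 25 min |  |

| run | time / min | G / % | J / % |
|---|---|---|---|
| cedar | 2.00 | 4.7 | 0 |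
| cedar | 6.00 | 12.0 | 0 |
| cedar | 12.0 | 21.2 | 0 |
| cedar | 20.0 | 30.4 | 0.5 |
| cedar | 25.0 | 33.5 | 0 |
| larch | 6.00 | 10.6 | 0 |
| larch | 12.0 | 21.0 | 0.1 |
| larch | 20.0 | 29.2 | 0.6 |
| larch | 25.0 | 32.3 | 1.5 |
| larch | 30.0 | 37.4 | 0 |

(scatter of a reading: 1 percentage point)

- the set-up with the highest amount of G at the outlet or at the end, in percent of the E put in ("none" if the first two lie within 2 percentage points) (zeta / eta / none)
- amount of G at the outlet or at the end, in percent of the E put in, zeta
- amount of G at the outlet or at the end, in percent of the E put in, eta

- the stated concentrations are those of everything mixed, before any reaction; amounts are the same in each set-up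
- the earlier runs were made in a closed, stirred flask

At 12.0 min the cedar run reads 21.2% and the larch run 21.0%, so within the scatter the fractions of the charge don't follow the concentration between these two charges, and you may reckon with first-order steps. The cedar reading at 6.00 min gives a formation constant k of 0.0213 min⁻¹, and k times 25 min is a = 0.533, the Damköhler number.

Now take two extremes. If G stays once formed, zeta holds 41.3% and eta, a over one plus a, holds 34.8%. If G leaves with the same constant k, zeta holds 31.3% and eta 22.7%. The cedar reading at 25.0 min, 33.5%, lies below the first zeta figure and above the second, so I place eta between its two figures.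

Over this time G stands close to kt times the exponential of minus the mean of k and L, times t. The cedar reading therefore gives L = 0.0158 min⁻¹, my estimate, with the scatter of that reading, of the first-order constant with which G leaves. Dividing a over one plus a by one plus L times the residence time, I get 24.9% for eta, and I take the cedar reading for zeta, so I say zeta.

The forecast also says zeta, with 34% for zeta and 27.5% for eta, but it reads the fall of its apparent first-order constant as one that “suggests an approach to equilibrium”, where I reckon with a loss.

The simulation gives zeta, with 33.7% for zeta and 25.3% for eta, under this scheme:

    E → G (k = 0.0210 min⁻¹)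
    G → Z (k = 0.00250 min⁻¹)
    Z → Q (k = 0.0540 min⁻¹)
    Q → J (k = 0.00310 min⁻¹)
    G → D (k = 0.0120 min⁻¹)

G turns into D with a half-life of 58 min, shorter than the 4.6 h of its turning into Z. That second half-life is long against the 25 min of zeta. In the flow tank at a residence time of 250 min, L gives 17.0%, and the tank holds 18.2%.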